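The leftover is what I follow in this flask: 1.25 mM of free catalyst charged, less 0.61 mM of impurity, gives 0.640 mM. This is the surplus catalyst, the catalyst remaining in its working forms, free or bound, once each impurity has taken one catalyst, with the impurity as limiting reagent of that side reaction.

| setting | teal | ochre | red | flask |
|---|---|---|---|---|
| substrate | 0.050 M | 0.050 M | 0.050 M | 0.050 M |
| free catalyst | 2.5 mol% | 2.5 mol% | 5 mol% | 2.5 mol% |
| impurity | 0.30 mM | 1.2 mM | 0.61 mM | 0.61 mM |
| remark | run made earlier | run made earlier | run made earlier |  |

| run | time / h | product / % | substrate / % |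
|---|---|---|---|
| teal | 1.00 | 23.8 | 14.0 |
| teal | 2.00 | 30.6 | 4.4 |
| teal | 3.00 | 33.2 | 2.4 |
| teal | 4.00 | 33.6 | 0.7 |
| teal | 5.00 | 33.6 | 0 |
| teal | 6.00 | 34.7 | 0 |
| ochre | 1.00 | 1.1 | 21.0 |
| ochre | 2.00 | 2.5 | 11.9 |
| ochre | 3.00 | 2.4 | 8.4 |
| ochre | 4.00 | 2.7 | 5.5 |
| ochre | 5.00 | 3.3 | 4.7 |
| ochre | 6.00 | 3.6 | 3.2 |
| red | 0.500 | 30.0 | 21.5 |
| red | 1.50 | 44.0 | 3.7 |
| red | 3.00 | 47.8 | 0.3 |
| red | 5.00 | 47.9 | 0.1 |
| red | 6.00 | 48.1 | 0.2 |

(each reading ± 0.5 percentage points)

* factor on the rate of making product when 5.0 % of the substrate are converted if free catalyst is charged twice over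
* factor on the rate when 5.0 % of the substrate are converted if free catalyst is charged at 12 mol% instead

- percent here means substrate units held: one homo dimer counts as two
- reactions considered so far: substrate + free catalyst <-> catalyst intermediate A; catalyst intermediate A <-> catalyst intermediate B; catalyst intermediate B -> free catalyst + product; free catalyst + impurity -> spent catalyst; 2 substrate -> homo dimer

Two colleagues dispute the asked factors. The first holds that the rate follows the catalyst charged, arguing that the impurity acts too late to count at 5.0 % conversion. Doubling the charge then gives a factor of two, and 12 mol% gives 4.80.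

The second points to teal and ochre, which have equal charges of catalyst but read 34.7 % and 3.6 % product after 6.00 h. Their surpluses are 0.950 mM and 0.0500 mM, and the charge cannot tell these runs apart. The red run, which is the doubled recipe, has a surplus of 1.89 mM and reads 48.1 % after 6.00 h.

I side with the second and freeze the surplus from the start. Taking the rate as proportional to it, I get 2.95 for doubling and 8.42 for 12 mol%.

The forecast gives 2.9 and 8, the second below my figure, on the ground “Product rate is thus roughly first order in active catalyst”.

The simulation gives 2.83 and 6.26.

    substrate + free catalyst ⇌ catalyst intermediate A (K = 6.80 /M, k = 55.0 /M/min)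
    catalyst intermediate A ⇌ catalyst intermediate B (K = 1.70, k = 21.0 /min)
    catalyst intermediate B → free catalyst + product (k = 2.10 /min)
    free catalyst + impurity → spent catalyst (k = 17000 /M/min)
    2 substrate → homo dimer (k = 0.610 /M/min)

Doubling lands near the surplus reckoning, while 6.26 lies between 4.80 and 8.42. In this flask, spent catalyst stands at 48.8 % after 0.800 h, matching the 48.8 % the impurity allows. Removing the reaction of free catalyst with impurity raises this flask's rate at 5.0 % conversion by a factor of 1.90, one part of the story, close to charge over surplus, 1.95. The first colleague's view holds in that same case without this reaction, where the apparent order in free catalyst falls from 1.9 to 0.97.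

The readings stem from a simulated flask from invented constants; scatter was added.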